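The north-east flask is the one asked about, and we have its readings up to 6.00 d.

- north-east: starting material 0.050 M; second substrate 0.050 M; solid reagent 0.090 M; free catalyst 1.4 mM; the very flask that is asked about, followed so far
- flask: starting material 0.050 M; second substrate 0.0500 M; solid reagent 0.0900 M; free catalyst 1.4 mM; time 6.0 d

- north-east (time / d: target / %, starting material / %): 0.333: 8, 95; 0.833: 18, 85; 1.67: 23, 77; 2.50: 31, 68; 4.00: 33, 62; 5.00: 34, 64; 6.00: 35, 60

(standard deviation of a reading: 2 percentage points)

- beta: at 6.0 d take out 90% of the target then present, then wait 6.0 d
- epsilon: change nothing and wait 6.0 d more
- zeta: at 6.0 d add free catalyst, 50.0% of the amount charged, then wait 6.0 d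
- delta: at 6.0 d add starting material, 50.0% of the amount charged, then wait 6.0 d

- solid reagent is a solid; its amount is given per volume of the solution
- removed target is counted in
- at the start none of the solid reagent is in solution
- additions bring no volume worth counting

- target, in percent of the starting material first charged, at 6.0 d
- what to do for the largest gain in target; "none" if nothing gains more than 2 percentage points (beta / epsilon / zeta / delta / none)
- target present, with what was taken out counted in, in percent of the starting material first charged, after beta
- target present, with what was taken out counted in, in percent of the starting material first charged, after epsilon

In the north-east readings the target rose from 33% at 4.00 d to 35% at 6.00 d, with a scatter of 2 percentage points, while 60% of the starting material stood unused. A reverse step could fit this single run as well, but we bet on a dying catalyst, the smallest charge in the flask. The bench rule for such a stall is to count turnovers. With 35% of 0.050 M made on 1.4 mM of free catalyst, we get 12.5: this N is the target made per free catalyst charged, the turnover number.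

The rule says that in this flask each further free catalyst buys N more, provided it works as the first charge did. It stops working where the target so bought would pass the starting material left, and in the north-east readings the ratio of starting material left to target made puts that border at 1.71 of the catalyst charge. Zeta adds 50.0% of the charge, which lies inside it. So we commit to 35% now and to zeta as best, with a gain of 18 points. Beta, epsilon and delta should each gain less than 2 points and leave the target where it stands.

The forecast gave 35% now, 35.5% after epsilon and 47% after beta, chose beta, and held that “Reversibility or target inhibition seems likeliest”.

The flask gives 35.3% now and 35.3% after epsilon, 35.3% after beta. The best choice is zeta, which gains 36 points, against 0.05 points for beta, 0.05 points for epsilon and 0.089 points for delta.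

    2 free catalyst → spent catalyst A (k = 25.0 M⁻¹ h⁻¹)
    second substrate + partner + free catalyst → free catalyst + second product (k = 26000 M⁻² h⁻¹)
    solid reagent ⇌ partner, rate k3*(cs3 - [partner]) while solid is left; crystals form when [partner] > cs3 (solubility = 16.0 mM, k = 0.0710 h⁻¹)
    free catalyst → spent catalyst B (k = 0.0560 h⁻¹)
    starting material + partner + free catalyst → free catalyst + target (k = 14000 M⁻² h⁻¹)

Our choice stands, but the gain under zeta comes to 25.8 target per added free catalyst, twice N. One reason for that gain is the slow dissolving of the solid reagent: in the run with quick dissolving, zeta gains 1.2 points instead of 36 points. So watch the partner, which stands at 0.00147 M at 0.600 d and 0.0158 M at 6.00 d, when free catalyst is down to 0.0140%. In the neighbour flask with 0.085 M of second substrate, free catalyst also ends at 0.0140%, and N falls to 10.1.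

The earlier runs and the new flask are calculated on assumed constants; the scatter is artificial.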